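The numbers in the tables stem from a simulated flask for substances that don't exist, and the scatter is random.

Choose which flask to charge.

| setting | blue | violet | cedar | alder |
|---|---|---|---|---|
| left-handed substrate | 0.032 M | 0.051 M | 0.023 M | 0.023 M |
| right-handed substrate | 0.032 M | 0.051 M | 0.023 M | 0.023 M |
| partner | 0.046 M | 0.046 M | 0.0460 M | 0.0460 M |
| catalyst | 34 µM | 34 µM | 34 µM | 34 µM |
| added ligand | 46 µM | 46 µM | 46 µM | 46 µM |
| temperature | −20 °C | −8 °C | 0 °C | −15 °C |
| remark | run made earlier | run made earlier |  |  |
| time |  |  | 15 h | 15 h |

1. which flask leads in excess of left-handed product over right-handed product ("all alike" within 1.5 percentage points) (cedar / alder / all alike)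
2. excess of left-handed product over right-handed product at the end, cedar
3. excess of left-handed product over right-handed product at the end, alder

- catalyst is single-handed; left-handed substrate and right-handed substrate are mirror images of each other, charged as a racemate, each of them at the stated concentration
- an excess is the difference of the two amounts in percent of their sum
- an excess is below zero if the other one leads

| run | time / h | left-handed product / % | right-handed product / % | left-handed substrate / % |
|---|---|---|---|---|
| blue | 8.00 | 6.1 | 0.9 | 43.2 |
| blue | 15.0 | 9.2 | 2.0 | 40.2 |
| blue | 25.0 | 11.6 | 1.7 | 37.1 |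
| blue | 30.0 | 12.9 | 0.9 | 36.3 |
| violet | 3.00 | 4.5 | 0.5 | 46.2 |
| violet | 6.00 | 6.2 | 0 | 43.7 |
| violet | 10.0 | 10.4 | 0.1 | 41.0 |
| violet | 12.0 | 11.2 | 0 | 39.1 |

(readings scatter by 1 percentage point)

Assume each substrate is used at a rate proportional to its own amount, with a common factor for catalyst and partner. Let f_L and f_R be the fractions of left-handed and right-handed substrate left. Dividing the two rate equations and integrating gives ln f_L = s ln f_R, where s, the selectivity factor, is the ratio of the two rate constants. Time drops out, and the excess of left-handed over right-handed product is e = (f_R − f_L)/(2 − f_L − f_R).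

Summing logarithms over the 4 blue readings, taking f_R from the right-handed product, gives s = 8.80. This is a rough reading: those right-handed readings sum to 5.5 percentage points, with a scatter of 2 points on the sum.

With this s, violet should sum to 3.7 points, and it shows 0.6 points. A gap of that size on so scattered a sum shows no secure temperature effect, so I carry blue's s.

Alder lies nearer blue in temperature than cedar does. Taking blue's f_L at 15.0 h, 80.4%, as a stand-in gives an estimate for alder of 77.8%. I assume s falls on warming, an assumption of mine and no reading from these runs, so I put cedar lower and charge alder.

The forecast differs, with cedar leading at 93% against 84% for alder: “Cedar probably leads, but with moderate confidence”.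

The flasks give alder as the leader, with cedar 70.9% and alder 78.1%.

    partner → decomposed reagent (k = 0.0918 /h, Ea = 86.0 kJ/mol)
    partner + catalyst + right-handed substrate → catalyst + right-handed product (k = 6450 /M²/h, Ea = 48.0 kJ/mol)
    partner + catalyst + left-handed substrate → catalyst + left-handed product (k = 43200 /M²/h, Ea = 36.0 kJ/mol)
    catalyst + added ligand ⇌ idle complex (K = 29200 /M, k = 4280 /M/h, Ea = 40.0 kJ/mol, ΔH = 15.0 kJ/mol)
    (constants at 0 °C)

With alder's remaining 77% of left-handed substrate, s gives 77.4%. Cedar's remaining 73% gives 76.9% against that flask's 70.9%, so the reckoning parts from cedar; in the equations the right-handed path has the activation energy higher by 12.0 kJ/mol. The neighbouring flask, alder with 1.4 × 10⁻⁴ M of catalyst, keeps 37% of its left-handed substrate, for which s gives 71.1%; its simulated excess is 71.9%.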